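**Retrosynthetic overview**

1. Target numbering: C1 (CH2SO2CH3), C2 and C3 (Br), C4 and C5 (OH), C6 (H). The sulfone is cut last at CH2–S (methanesulfinate on a benzylic bromide); the C2 bromine goes back to nitrogen (Sandmeyer) and the C3 bromine to bromination ortho to that amine.
2. Feature used: the run CH2–C1–C6(H)–C5(O)–C4(O)–C3 of the benzene ring is the carbon chain CH2–C2–C3(H)–C4(=O)–C5(O)–C6 of kojic acid, and the pyranone oxygen sits where arene C2 is missing. That carbon comes from nitromethane, which forms C1–C2 and C2–C3 and leaves the nitrogen that later becomes the C2 bromine.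
3. The benzylic heteroatom takes no part in the ring formation and is carried as OCH3, not as sulfur. A CH2SO2CH3 group ortho to a diazonium group would be expected to couple to a 3-sulfonylindazole, and a sulfide would not tolerate NBS and nitrous acid. BBr3 at the end turns ArCH2OCH3 into ArCH2Br while it frees the catechol.
4. Ring order: the 4-pyranone of kojic acid is kept through step 1; the benzene ring, the only ring of the target, is formed in step 2; steps 3 to 8 adjust substituents.

Key step: step 2

Remark: pyranone atoms are numbered O1, C2 (side chain), C3, C4 (C=O), C5 (OCH3), C6 (H); the o-nitrobenzylic ethers 7 and 8 are light-sensitive and are handled in amber glassware.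

**Route**

Step 1
Reactants: 1 kojic acid
Product: 2 5-methoxy-2-(methoxymethyl)-4H-pyran-4-one
Conditions: NaH (2.4 equiv), MeI (3 equiv), DMF, 0 °C to rt
Reagents that add atoms: iodomethane, CI
Why: Williamson etherification, in which NaH deprotonates the enolic and the primary hydroxyl and iodomethane alkylates both oxygens, while the vinylogous ester carbonyl is not alkylated by iodomethane.

Step 2
Reactants: 2 5-methoxy-2-(methoxymethyl)-4H-pyran-4-one; 3 nitromethane
Product: 7 2-methoxy-5-(methoxymethyl)-4-nitrophenol, via Michael adduct 4 (not isolated), via open-chain nitro dione 5 (not isolated), via cyclic nitro aldol 6 (not isolated)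
Conditions: 3 (3 equiv), KOtBu (3 equiv), tBuOH/THF, rt to 70 °C, amber flask; then 1 M HCl
Reagents that add atoms: none
Why: The potassium nitronate of 3 should add in conjugate (Michael) fashion to the unsubstituted α-carbon C6 of the pyranone to give the enolate of 4, which expels the ring oxygen by E1cB β-elimination and opens to the enolate of the 1,3-dione 5, whose C5=C6 geometry can equilibrate through the delocalised nitronate. The nitronate carbon of (E)-5 then attacks the released C2 ketone in an intramolecular Henry (nitroaldol) addition, a 6-exo-trig closure that forms the only ring (carbocycle 6), and E1cB loss of water followed by loss of the acidic proton next to nitrogen gives the 4-nitrophenolate, so that the two new ring bonds run from the nitromethane carbon to old C6 and to old C2. The closest known reaction type is the nitromethane/alkoxide conversion of 2,6-dialkyl-4-pyranones into 4-nitrophenols and of pyrylium salts into nitroarenes, together with the oxygen-for-nitrogen exchange of kojic ethers to 4-pyridinones, which runs through the same addition, opening and reclosure. No stereocentre has to be controlled, because those of 4 and 6 are erased on aromatisation. The step needs attack at an α-carbon and not at the carbonyl carbon, which the vinylogous ester character of that carbonyl (poorly electrophilic, 1,2-addition reversible) should secure; the choice between the two α-carbons does not matter, since the new carbon ends between them either way, and the ether side chain offers no C–H that competes with nitromethane for the base.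

Step 3
Reactants: 7 2-methoxy-5-(methoxymethyl)-4-nitrophenol
Product: 8 1,2-dimethoxy-4-(methoxymethyl)-5-nitrobenzene
Conditions: MeI (1.5 equiv), K2CO3 (2 equiv), DMF, rt, amber flask
Reagents that add atoms: iodomethane, CI
Why: Williamson O-methylation of the acidic 4-nitrophenol, which masks the oxygen para to nitrogen so that the later aniline is not an oxidation-prone p-aminophenol.

Step 4
Reactants: 8 1,2-dimethoxy-4-(methoxymethyl)-5-nitrobenzene
Product: 9 4,5-dimethoxy-2-(methoxymethyl)aniline
Conditions: H2 (1 atm), 5% Pt/C, EtOAc, rt
Reagents that add atoms: none
Why: Catalytic hydrogenation of the aromatic nitro group to the aniline, with platinum on carbon chosen because it reduces nitroarenes without hydrogenolysis of the benzylic ether.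

Step 5
Reactants: 9 4,5-dimethoxy-2-(methoxymethyl)aniline
Product: 10 2-bromo-3,4-dimethoxy-6-(methoxymethyl)aniline
Conditions: NBS (1.0 equiv), MeCN, −20 to 0 °C, dark
Reagents that add atoms: N-bromosuccinimide, O=C1CCC(=O)N1Br
Why: Electrophilic aromatic bromination in which the amino group is the strongest donor, its para position carries a methoxy group and its other ortho position the side chain, so that bromine should enter the one free ortho position (C3 of the target), which is also ortho to a methoxy group.

Step 6
Reactants: 10 2-bromo-3,4-dimethoxy-6-(methoxymethyl)aniline
Product: 12 2,3-dibromo-4,5-dimethoxy-1-(methoxymethyl)benzene, via diazonium bromide 11 (not isolated)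
Conditions: NaNO2 (1.1 equiv), 48% aq HBr, MeCN, 0 °C; then CuBr (1 equiv), 48% aq HBr, 0 °C to rt
Reagents that add atoms: hydrogen bromide, Br; copper monobromide CuBr, [Cu+].[Br-]
Why: Sandmeyer reaction, in which nitrous acid converts the hindered aniline into diazonium salt 11 and CuBr (monovalent copper) reduces it to the aryl radical, which takes bromine from the copper bromide so formed with loss of N2, while the ortho CH2OCH3 group has no acidic C–H that could couple with the diazonium nitrogen.

Step 7
Reactants: 12 2,3-dibromo-4,5-dimethoxy-1-(methoxymethyl)benzene
Product: 13 3,4-dibromo-5-(bromomethyl)benzene-1,2-diol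
Conditions: BBr3 (5 equiv), CH2Cl2, −78 °C to rt; ice-water quench, rapid extraction, crude used at once
Reagents that add atoms: boron tribromide, BrB(Br)Br
Why: Lewis acid ether cleavage, in which BBr3 demethylates both aryl methyl ethers and, through bromide attack at the benzylic carbon of the boron–ether adduct, turns the benzylic methyl ether into the benzylic bromide in the same operation.

Step 8
Reactants: 13 3,4-dibromo-5-(bromomethyl)benzene-1,2-diol; 14 sodium methanesulfinate
Product: 15 3,4-dibromo-5-(methylsulfonylmethyl)benzene-1,2-diol
Conditions: 14 (3 equiv), DMF, rt, argon; dilute aq HCl work-up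
Reagents that add atoms: none
Why: Nucleophilic substitution at the benzylic carbon, in which the ambident sulfinate is alkylated at sulfur by the soft benzylic bromide to give the sulfone, the sulfinate being too weak a base to deprotonate the catechol.

**Compound list**

1 | kojic acid, 5-hydroxy-2-(hydroxymethyl)-4H-pyran-4-one | OCC1=CC(=O)C(O)=CO1 | starting material
2 | 5-methoxy-2-(methoxymethyl)-4H-pyran-4-one | COCC1=CC(=O)C(OC)=CO1 | intermediate
3 | nitromethane | C[N+](=O)[O-] | starting material
4 | Michael adduct, 3-methoxy-6-(methoxymethyl)-2-(nitromethyl)-2,3-dihydro-4H-pyran-4-one, present as its enolate, drawn as the keto form, racemic, configuration at the two sp3 carbons not defined (not isolated) | COCC1=CC(=O)C(OC)C(C[N+](=O)[O-])O1 | intermediate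
5 | open-chain nitro dione, (5E)-1,5-dimethoxy-7-nitrohept-5-ene-2,4-dione, present as its enolate, the E isomer being the one that can close (not isolated) | COCC(=O)CC(=O)/C(OC)=C\C[N+](=O)[O-] | intermediate
6 | cyclic nitro aldol, 5-hydroxy-2-methoxy-5-(methoxymethyl)-4-nitrocyclohex-2-en-1-one, racemic mixture of diastereomers, both stereocentres lost on aromatisation (not isolated) | COCC1(O)CC(=O)C(OC)=CC1[N+](=O)[O-] | intermediate
7 | 2-methoxy-5-(methoxymethyl)-4-nitrophenol | COCc1cc(O)c(OC)cc1[N+](=O)[O-] | intermediate
8 | 1,2-dimethoxy-4-(methoxymethyl)-5-nitrobenzene | COCc1cc(OC)c(OC)cc1[N+](=O)[O-] | intermediate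
9 | 4,5-dimethoxy-2-(methoxymethyl)aniline | COCc1cc(OC)c(OC)cc1N | intermediate
10 | 2-bromo-3,4-dimethoxy-6-(methoxymethyl)aniline | COCc1cc(OC)c(OC)c(Br)c1N | intermediate
11 | 2-bromo-3,4-dimethoxy-6-(methoxymethyl)benzenediazonium bromide (not isolated) | COCc1cc(OC)c(OC)c(Br)c1[N+]#N.[Br-] | intermediate
12 | 2,3-dibromo-4,5-dimethoxy-1-(methoxymethyl)benzene | COCc1cc(OC)c(OC)c(Br)c1Br | intermediate
13 | 3,4-dibromo-5-(bromomethyl)benzene-1,2-diol | BrCc1cc(O)c(O)c(Br)c1Br | intermediate
14 | sodium methanesulfinate | CS(=O)[O-].[Na+] | starting material
15 | 3,4-dibromo-5-(methylsulfonylmethyl)benzene-1,2-diol | CS(=O)(=O)Cc1cc(O)c(O)c(Br)c1Br | target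

**Step count**

Total steps: 8. Longest linear sequence: 8 steps (1 to 15).

**Steps most likely to fail**

Step 2. The nitronate may only deprotonate or add reversibly at the carbonyl instead of adding at an α-carbon, the ring-opened enolate may condense with a second molecule faster than it closes, or the base may degrade the o-nitrobenzylic ether once the arene has formed. The fallback gives up the pyranone entry for this stretch, so it cannot branch from a compound of the route. It sets out from purchased (4,5-dimethoxy-2-nitrophenyl)methanol F1, which is O-methylated with MeI and Ag2O in CH2Cl2 at rt in the dark (Purdie etherification). This should give 8 directly; the route is rejoined at 8 and steps 1 to 3 fall away.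

Step 5. The very electron-rich aniline may be oxidised by NBS at nitrogen toward a quinone imine, or a second bromination may follow at the remaining ring position. The fallback sets out from 9 and tempers the ring as the anilide. Acetylation (Ac2O, pyridine, rt) should give N-[4,5-dimethoxy-2-(methoxymethyl)phenyl]acetamide F2. Bromination (NBS, MeCN, rt), again ortho to nitrogen and to the methoxy group, should give N-[2-bromo-3,4-dimethoxy-6-(methoxymethyl)phenyl]acetamide F3. Methanolysis of the amide (HCl in MeOH, reflux, in which any exchange at the benzylic ether is degenerate) should return the route at 10.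

Step 8. The p-hydroxybenzylic bromide 13 may ionise toward a quinone methide and be lost by self-condensation or hydrolysis before the sulfinate captures it. The fallback sets out from 12 and installs the sulfone before the phenols are unmasked. HBr in AcOH (33%, rt) should exchange only the benzylic ether and give 2,3-dibromo-1-(bromomethyl)-4,5-dimethoxybenzene F4. Substitution with 14 in DMF at 60 °C should give 2,3-dibromo-4,5-dimethoxy-1-(methylsulfonylmethyl)benzene F5. BBr3 in CH2Cl2 (−78 °C to rt) should then demethylate both aryl ethers and come back to the route at the target 15, replacing steps 7 and 8.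

**Further compounds**

F1 | step 2 | (4,5-dimethoxy-2-nitrophenyl)methanol (purchased) | COc1cc(CO)c(cc1OC)[N+](=O)[O-]
F2 | step 5 | N-[4,5-dimethoxy-2-(methoxymethyl)phenyl]acetamide | COCc1cc(OC)c(OC)cc1NC(C)=O
F3 | step 5 | N-[2-bromo-3,4-dimethoxy-6-(methoxymethyl)phenyl]acetamide | COCc1cc(OC)c(OC)c(Br)c1NC(C)=O
F4 | step 8 | 2,3-dibromo-1-(bromomethyl)-4,5-dimethoxybenzene | COc1cc(CBr)c(Br)c(Br)c1OC
F5 | step 8 | 2,3-dibromo-4,5-dimethoxy-1-(methylsulfonylmethyl)benzene | COc1cc(CS(C)(=O)=O)c(Br)c(Br)c1OC
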